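**Retrosynthetic overview**
- Target ⇐ invertive chlorination of a (6R)-allylic alcohol made by late allylic C6–H hydroxylation; the 8-OH/C7–O γ-lactone ⇐ epoxidation–lactonisation of an (E)-C7=C8 β,γ-unsaturated acid.
- Ten-membered ring ⇐ anionic oxy-Cope ring expansion (six → ten) of a trans-decalin carrying an axial vinyl group on C8 and an equatorial allenyl group on C3. This single step gives the macro-ring, the (3Z)-alkene, the C5 exocyclic methylene and an (E)-enolate, trapped as the enol triflate.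
- Allenyl ketone ⇐ propargyl vinyl ether Claisen rearrangement on ring B; ring A oxygenation ⇐ diene dihydroxylation, then hydroxyl-directed epoxidation.
- Decalin ⇐ catalytic asymmetric Diels–Alder reaction of 2-methoxy-5-methylbenzoquinone (ring B) with a 2-siloxypentadiene (forms ring A), then C10 epimerisation to the trans ring fusion.
- Ring order: ring B (quinone) → ring A (cycloaddition) → ten-membered ring (ring B is opened) → γ-lactone.

Numbering: briarane numbering is used for every intermediate (C1 bears Me-15; ring A = C1, C10–C14; ring B = C1, C2, C3, C8, C9, C10; Me-20 on C11; C17 bears Me-18; C19 is the lactone carbonyl); in the decalins β is the face of Me-15 and α the face of H-10.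
Assumption: the (R)-BINOL–titanium catalyst of step 2 gives the enantiomer drawn; if it gives the antipode, the (S)-ligand is used and nothing else changes.

Step 1
Reactants: 1 (E)-pent-3-en-2-one
Product: 2 (E)-2-(tert-butyldimethylsilyloxy)penta-1,3-diene
Conditions: tBuMe2SiOTf, Et3N, Et2O, 0 °C → rt
Reagents that add atoms: tert-butyldimethylsilyl triflate CC(C)(C)[Si](C)(C)OS(=O)(=O)C(F)(F)F
Why: Soft enolisation on the methyl side (silyl dienol ether formation) gives the 2-siloxy diene with the (E)-propenyl unit intact.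

Step 2
Reactants: 2 (E)-2-(tert-butyldimethylsilyloxy)penta-1,3-diene; 3 2-methoxy-5-methyl-1,4-benzoquinone
Product: 4 cis-fused Diels–Alder adduct (Me-15 β; H-10 β; 11-Me α; 8-OMe enedione; 13-silyl enol ether)
Conditions: (R)-BINOL (20 mol%), TiCl2(OiPr)2 (20 mol%), 4 Å MS, PhMe, −40 → −20 °C
Reagents that add atoms: none
Why: Chiral Lewis acid-catalysed quinone Diels–Alder reaction in which two-point binding of titanium to the C1 carbonyl and the methoxy oxygen of 3 activates the methyl-bearing C=C, so the CH2 terminus of the diene bonds to the methyl-bearing carbon (quaternary C1) and endo addition on the open face sets C1, with cis C10 and C11 that are corrected or erased later.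

Step 3
Reactants: 4 cis-fused Diels–Alder adduct
Product: 5 trans-fused enedione (Me-15 β; H-10 α)
Conditions: DBU (0.2 equiv), PhMe, 25 °C
Reagents that add atoms: none
Why: Base-mediated epimerisation at C10 (α to the C9 ketone) gives the thermodynamically preferred trans-decalin, setting H-10 anti to Me-15.

Step 4
Reactants: 5 trans-fused enedione
Product: 6 9β-hydroxy vinylogous ester
Conditions: NaBH4, CeCl3·7H2O, MeOH/CH2Cl2, −78 °C
Reagents that add atoms: none
Why: Luche 1,2-reduction of the more electrophilic C9 ketone (the C2 carbonyl is a deactivated vinylogous ester), with hydride entering anti to the axial Me-15 to give the axial 9β-alcohol (sets C9).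

Step 5
Reactants: 6 9β-hydroxy vinylogous ester
Product: 7 9β-(4-methoxybenzyl) ether
Conditions: NaH, 4-MeOC6H4CH2Cl, Bu4NI (cat.), DMF, 0 °C
Reagents that add atoms: 4-methoxybenzyl chloride COc1ccc(CCl)cc1
Why: Williamson etherification; unlike a silyl ether, the benzyl-type ether cannot migrate to the neighbouring C8 alkoxide in step 16 and is removed oxidatively late.

Step 6
Reactants: 7 9β-(4-methoxybenzyl) ether
Product: 8 ring A 11-en-13-one
Conditions: Pd(OAc)2 (1.1 equiv), MeCN, 25 °C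
Reagents that add atoms: none
Why: Saegusa–Ito oxidation in which the palladium enolate at C12 loses the β-hydrogen at C11 to give the C11=C12 enone (the C11 stereocentre is erased).

Step 7
Reactants: 8 ring A 11-en-13-one
Product: 9 ring A 13-triflyloxy-11,13-diene
Conditions: LiN(iPr)2, THF, −78 °C; then PhNTf2, −78 → 0 °C
Reagents that add atoms: N-phenylbis(trifluoromethanesulfonimide) O=S(=O)(N(c1ccccc1)S(=O)(=O)C(F)(F)F)C(F)(F)F
Why: Kinetic α'-deprotonation at C14 and O-triflation give the 2-triflyloxy-1,3-diene; the ring B vinylogous ester has no α'-hydrogen and its γ C9–H lies in the plane of the π system.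

Step 8
Reactants: 9 ring A 13-triflyloxy-11,13-diene
Product: 10 ring A 11,13-diene
Conditions: Pd(OAc)2 (5 mol%), PPh3 (10 mol%), HCO2H, Bu3N, DMF, 60 °C
Reagents that add atoms: none
Why: Palladium-catalysed formate reduction of the alkenyl triflate (oxidative addition, decarboxylation to the hydride, reductive elimination) gives the ring A diene and leaves the methyl vinylogous ester alone.

Step 9
Reactants: 10 ring A 11,13-diene
Product: 11 8-(prop-2-ynyloxy) vinylogous ester
Conditions: HC≡CCH2OH (20 equiv), NaH (0.2 equiv), THF, 25 °C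
Reagents that add atoms: prop-2-yn-1-ol C#CCO
Why: Conjugate addition–elimination of propargyl alkoxide at C8 exchanges methoxy for propargyloxy without regiochemical scrambling; it follows the palladium steps because a propargyl vinylogous ester would ionise on zerovalent palladium.

Step 10
Reactants: 11 8-(prop-2-ynyloxy) vinylogous ester
Product: 12 11α,12α-diol
Conditions: OsO4 (2 mol%), NMO, acetone/H2O (10:1), 0 °C
Reagents that add atoms: osmium tetroxide O=[Os](=O)(=O)=O; N-methylmorpholine N-oxide C[N+]1([O-])CCOCC1; water O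
Why: Upjohn dihydroxylation in which OsO4 takes the more electron-rich trisubstituted C11=C12 end of the diene from the α face, opposite the axial Me-15, giving the cis diol with Me-20 β (sets C11 and C12).

Step 11
Reactants: 12 11α,12α-diol
Product: 13 13α,14α-epoxy-11α,12α-diol
Conditions: VO(acac)2 (5 mol%), tBuOOH, CH2Cl2, 0 °C
Reagents that add atoms: tert-butyl hydroperoxide CC(C)(C)OO
Why: Hydroxyl-directed vanadium-catalysed epoxidation of the cyclic allylic alcohol delivers oxygen syn to the 12α-OH (sets C13 and C14); the cis epoxy alcohol cannot undergo Payne rearrangement.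

Step 12
Reactants: 13 13α,14α-epoxy-11α,12α-diol
Product: 14 2β,11α,12α-triol (3-alkoxyallyl alcohol)
Conditions: iBu2AlH, CH2Cl2, −78 °C; aq. potassium sodium tartrate
Reagents that add atoms: none
Why: 1,2-reduction of the vinylogous ester carbonyl with axial hydride attack from the α face, anti to the adjacent axial Me-15, gives the equatorial 2β-alcohol (sets C2).

Step 13
Reactants: 14 2β,11α,12α-triol
Product: 15 2β,11α,12α-tris(triethylsilyl) ether
Conditions: Et3SiOTf (4 equiv), 2,6-lutidine, CH2Cl2, −78 → 0 °C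
Reagents that add atoms: triethylsilyl triflate CC[Si](CC)(CC)OS(=O)(=O)C(F)(F)F
Why: Silylation of the allylic, secondary and tertiary hydroxyls with the silyl triflate under buffered conditions that spare the acid-labile 3-alkoxyallyl alcohol.

Step 14
Reactants: 15 2β,11α,12α-tris(triethylsilyl) ether
Product: 16 3α-allenyl 8-ketone
Conditions: PhMe (0.02 M, base-washed glass), 125 °C, sealed tube
Reagents that add atoms: none
Why: Propargyl vinyl ether Claisen (Saucy–Marbet) rearrangement in which the suprafacial [3,3] shift delivers C4 to the α face of C3, the β face being blocked by Me-15, the 2β-silyloxy and the 9β-benzyloxy groups, giving the equatorial allenyl ketone.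

Step 15
Reactants: 16 3α-allenyl 8-ketone
Product: 17 8α-vinyl-8β-ol
Conditions: CH2=CHMgBr, LaCl3·2LiCl (0.3 equiv), THF, −78 °C
Reagents that add atoms: vinylmagnesium bromide C=C[Mg]Br
Why: Grignard 1,2-addition (the lanthanum salt suppresses enolisation) by axial α-face attack anti to the axial 9β-alkoxy group (polar Felkin–Anh), which places the vinyl group axial and cis to the equatorial allenyl group.

Step 16
Reactants: 17 8α-vinyl-8β-ol
Product: 20 (3Z,7Z)-enol triflate of the ten-membered ring with 5(16)-methylene, via potassium alkoxide 18 (not isolated), via potassium enolate 19 (not isolated)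
Conditions: KN(SiMe3)2, 18-crown-6, THF, −78 → 0 °C; then PhNTf2, −78 °C
Reagents that add atoms: N-phenylbis(trifluoromethanesulfonimide) O=S(=O)(N(c1ccccc1)S(=O)(=O)C(F)(F)F)C(F)(F)F
Why: Proposed new method: an anionic oxy-Cope ring expansion whose 5,6-π bond is the proximal double bond of an allene, the closest known reactions being the anionic oxy-Cope expansion of cis-1,2-dialkenylcyclohexanols to cyclodecenones and the thermal Cope rearrangement of 1,2,6-heptatrienes; in the locked chair transition state (axial vinyl, equatorial allenyl, equatorial alkoxide) the C3–C2 bond is axial and the C8–C9 bond equatorial on the Cope chair, so C3=C4 forms Z and the enolate E, the central allene carbon C5 keeps its C=CH2 bond, loss of the allene plus enolate formation makes the normally uphill six-to-ten expansion downhill, and O-triflation fixes the C7=C8 geometry.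

Step 17
Reactants: 20 (3Z,7Z)-enol triflate
Product: 21 methyl 2-(cyclodecatrienyl)propanoate (C8–C17 bond; C17 epimers)
Conditions: CH3CHBrCO2Me, Zn, THF, 25 °C; then 20, Pd2(dba)3 (2.5 mol%), XPhos (10 mol%), THF, 45 °C
Reagents that add atoms: methyl 2-bromopropanoate CC(Br)C(=O)OC
Why: Palladium-catalysed Negishi-type coupling of the alkenyl triflate with the Reformatsky reagent (α-alkenylation of an ester) with retention of alkene geometry; C17 forms as a mixture that step 20 corrects.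

Step 18
Reactants: 21 methyl ester (C17 epimers)
Product: 22 β,γ-unsaturated carboxylic acid (C17 epimers)
Conditions: KOSiMe3, THF, 25 °C; then aq. KHSO4
Reagents that add atoms: none
Why: Anhydrous silanolate cleavage of the methyl ester, mild enough not to move the β,γ-alkene into conjugation.

Step 19
Reactants: 22 β,γ-unsaturated carboxylic acid
Product: 24 8-hydroxy-19,7-lactone (C17 epimers), via epoxy acid 23 (not isolated)
Conditions: mCPBA (1.05 equiv), NaHCO3, CH2Cl2, −20 → 0 °C
Reagents that add atoms: 3-chloroperoxybenzoic acid O=C(OO)c1cccc(Cl)c1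
Why: Peracid epoxidation of the most electron-rich, strained (E)-trisubstituted alkene on its outer face, then anti opening of the β,γ-epoxy acid at C7 by the carboxyl group (hydroxy-lactonisation); anti addition across the (E)-C7=C8 bond gives exactly the target relation of 8-OH and the C7 lactone oxygen, and outer-face attack on the conformer delivered by the oxy-Cope chair fixes both relative to C9 (sets C7 and C8).

Step 20
Reactants: 24 8-hydroxy-19,7-lactone (C17 epimers)
Product: 25 (17R)-8-hydroxy-19,7-lactone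
Conditions: DBU (0.3 equiv), PhMe, 60 °C
Reagents that add atoms: none
Why: Base-mediated epimerisation α to the lactone carbonyl gives the more stable epimer, with Me-18 trans to the bulkier C9 branch on C8 and cis to 8-OH (sets C17).

Step 21
Reactants: 25 (17R)-8-hydroxy-19,7-lactone
Product: 26 9-ol
Conditions: DDQ, CH2Cl2/pH 7 buffer (10:1), 0 °C
Reagents that add atoms: none
Why: Oxidative cleavage of the 4-methoxybenzyl ether (hydride abstraction, hydrolysis of the oxocarbenium ion); the ring diene is held away from s-cis and does not cycloadd to the quinone.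

Step 22
Reactants: 26 9-ol
Product: 27 9-acetate
Conditions: Ac2O, DMAP, pyridine, CH2Cl2, 25 °C
Reagents that add atoms: acetic anhydride CC(=O)OC(C)=O
Why: DMAP-catalysed acetylation of the only free secondary alcohol; the tertiary 8-OH does not react.

Step 23
Reactants: 27 9-acetate
Product: 28 2,11,12-triol
Conditions: Bu4NF, AcOH (1:1), THF, 0 → 25 °C
Reagents that add atoms: none
Why: Buffered fluoride cleavage of the three triethylsilyl ethers; acetate, lactone and epoxide tolerate fluoride/acetic acid.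

Step 24
Reactants: 28 2,11,12-triol
Product: 29 2,12-dibutanoate (6-deschloro target)
Conditions: (PrCO)2O, DMAP, Et3N, CH2Cl2, 0 → 25 °C
Reagents that add atoms: butanoic anhydride CCCC(=O)OC(=O)CCC
Why: DMAP-catalysed acylation of the two secondary alcohols at C2 and C12; the tertiary 8- and 11-hydroxyls stay free.

Step 25
Reactants: 29 2,12-dibutanoate
Product: 30 (6R)-6-hydroxy compound
Conditions: SeO2 (0.5 equiv), tBuOOH, CH2Cl2, 25 °C
Reagents that add atoms: selenium dioxide O=[Se]=O; tert-butyl hydroperoxide CC(C)(C)OO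
Why: SeO2 allylic hydroxylation (ene reaction, then [2,3]-sigmatropic shift) of the 1,1-disubstituted C5=C16 alkene at its only allylic CH2, returning the double bond to the exocyclic position; the C6–H lying parallel to the π system on the outer face is replaced, which is predicted to give the (6R)-alcohol.

Step 26
Reactants: 30 (6R)-6-hydroxy compound
Product: 31 CNP0188106.1
Conditions: PPh3, Cl3CCOCCl3, CH2Cl2, 0 °C
Reagents that add atoms: hexachloroacetone O=C(C(Cl)(Cl)Cl)C(Cl)(Cl)Cl
Why: Appel-type chlorination of the allylic alcohol with Ph3P/hexachloroacetone proceeds by SN2 with inversion and without allylic transposition to give the (6S)-chloride; the tertiary alcohols do not react.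

**Compound list**
1 | (E)-pent-3-en-2-one | C/C=C/C(C)=O | starting material
2 | (E)-2-(tert-butyldimethylsilyloxy)penta-1,3-diene | C=C(O[Si](C)(C)C(C)(C)C)/C=C/C | intermediate
3 | 2-methoxy-5-methyl-1,4-benzoquinone | COC1=CC(=O)C(C)=CC1=O | starting material
4 | cis-fused adduct: 6-(tert-butyldimethylsilyloxy)-2-methoxy-4a,8-dimethyl-4a,5,8,8a-tetrahydronaphthalene-1,4-dione; Me-15 β, H-10 β, 11-Me α | COC1=CC(=O)[C@@]2(C)CC(O[Si](C)(C)C(C)(C)C)=C[C@@H](C)[C@H]2C1=O | intermediate
5 | trans-fused C10 epimer of 4 (H-10 α) | COC1=CC(=O)[C@@]2(C)CC(O[Si](C)(C)C(C)(C)C)=C[C@@H](C)[C@@H]2C1=O | intermediate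
6 | 9β-alcohol of 5 (axial OH, cis to Me-15; C2 vinylogous ester kept) | COC1=CC(=O)[C@@]2(C)CC(O[Si](C)(C)C(C)(C)C)=C[C@@H](C)[C@@H]2[C@@H]1O | intermediate
7 | 9β-(4-methoxybenzyl) ether of 6 | COC1=CC(=O)[C@@]2(C)CC(O[Si](C)(C)C(C)(C)C)=C[C@@H](C)[C@@H]2[C@@H]1OCc3ccc(OC)cc3 | intermediate
8 | ring A enone: C13 ketone, C11=C12 with Me-20 on C11 | COC1=CC(=O)[C@@]2(C)CC(=O)C=C(C)[C@@H]2[C@@H]1OCc3ccc(OC)cc3 | intermediate
9 | ring A dienyl triflate: C11=C12 and C13(OTf)=C14 | COC1=CC(=O)[C@@]2(C)C=C(OS(=O)(=O)C(F)(F)F)C=C(C)[C@@H]2[C@@H]1OCc3ccc(OC)cc3 | intermediate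
10 | ring A 11,13-diene | COC1=CC(=O)[C@@]2(C)C=CC=C(C)[C@@H]2[C@@H]1OCc3ccc(OC)cc3 | intermediate
11 | 8-(prop-2-ynyloxy) vinylogous ester of 10 | C#CCOC1=CC(=O)[C@@]2(C)C=CC=C(C)[C@@H]2[C@@H]1OCc3ccc(OC)cc3 | intermediate
12 | 11α,12α-diol (Me-20 β), 13-ene | C#CCOC1=CC(=O)[C@@]2(C)C=C[C@@H](O)[C@@](C)(O)[C@@H]2[C@@H]1OCc3ccc(OC)cc3 | intermediate
13 | 13α,14α-epoxy-11α,12α-diol | C#CCOC1=CC(=O)[C@@]2(C)[C@H]3O[C@H]3[C@@H](O)[C@@](C)(O)[C@@H]2[C@@H]1OCc4ccc(OC)cc4 | intermediate
14 | 2β,11α,12α-triol with C3=C8 propargyl enol ether | C#CCOC1=C[C@H](O)[C@@]2(C)[C@H]3O[C@H]3[C@@H](O)[C@@](C)(O)[C@@H]2[C@@H]1OCc4ccc(OC)cc4 | intermediate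
15 | tris(triethylsilyl) ether of 14 | C#CCOC1=C[C@H](O[Si](CC)(CC)CC)[C@@]2(C)[C@H]3O[C@H]3[C@@H](O[Si](CC)(CC)CC)[C@@](C)(O[Si](CC)(CC)CC)[C@@H]2[C@@H]1OCc4ccc(OC)cc4 | intermediate
16 | 3α-(propa-1,2-dienyl) 8-ketone (allenyl equatorial) | C=C=C[C@H]1[C@H](O[Si](CC)(CC)CC)[C@@]2(C)[C@H]3O[C@H]3[C@@H](O[Si](CC)(CC)CC)[C@@](C)(O[Si](CC)(CC)CC)[C@@H]2[C@H](OCc4ccc(OC)cc4)C1=O | intermediate
17 | 8α-vinyl-8β-ol (vinyl axial, cis to the allenyl group) | C=C=C[C@H]1[C@H](O[Si](CC)(CC)CC)[C@@]2(C)[C@H]3O[C@H]3[C@@H](O[Si](CC)(CC)CC)[C@@](C)(O[Si](CC)(CC)CC)[C@@H]2[C@H](OCc4ccc(OC)cc4)[C@@]1(O)C=C | intermediate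
18 | potassium alkoxide of 17 | C=C=C[C@H]1[C@H](O[Si](CC)(CC)CC)[C@@]2(C)[C@H]3O[C@H]3[C@@H](O[Si](CC)(CC)CC)[C@@](C)(O[Si](CC)(CC)CC)[C@@H]2[C@H](OCc4ccc(OC)cc4)[C@@]1([O-])C=C.[K+] | intermediate
19 | potassium (7Z)-enolate of the ring-expanded C8 ketone (3Z; 5(16)-methylene) | C=C1/C=C\[C@H](O[Si](CC)(CC)CC)[C@@]2(C)[C@H]3O[C@H]3[C@@H](O[Si](CC)(CC)CC)[C@@](C)(O[Si](CC)(CC)CC)[C@@H]2[C@H](OCc4ccc(OC)cc4)/C([O-])=C/C1.[K+] | intermediate
20 | (3Z,7Z)-8-triflyloxy triene (C9 and C6 trans across C7=C8) | C=C1/C=C\[C@H](O[Si](CC)(CC)CC)[C@@]2(C)[C@H]3O[C@H]3[C@@H](O[Si](CC)(CC)CC)[C@@](C)(O[Si](CC)(CC)CC)[C@@H]2[C@H](OCc4ccc(OC)cc4)/C(OS(=O)(=O)C(F)(F)F)=C/C1 | intermediate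
21 | methyl ester with the C17–C19 unit on C8 (C17 epimers) | C=C1/C=C\[C@H](O[Si](CC)(CC)CC)[C@@]2(C)[C@H]3O[C@H]3[C@@H](O[Si](CC)(CC)CC)[C@@](C)(O[Si](CC)(CC)CC)[C@@H]2[C@H](OCc4ccc(OC)cc4)/C(C(C)C(=O)OC)=C/C1 | intermediate
22 | carboxylic acid of 21 (C17 epimers) | C=C1/C=C\[C@H](O[Si](CC)(CC)CC)[C@@]2(C)[C@H]3O[C@H]3[C@@H](O[Si](CC)(CC)CC)[C@@](C)(O[Si](CC)(CC)CC)[C@@H]2[C@H](OCc4ccc(OC)cc4)/C(C(C)C(=O)O)=C/C1 | intermediate
23 | trans-7,8-epoxy acid (C17 epimers) | C=C1/C=C\[C@H](O[Si](CC)(CC)CC)[C@@]2(C)[C@H]3O[C@H]3[C@@H](O[Si](CC)(CC)CC)[C@@](C)(O[Si](CC)(CC)CC)[C@@H]2[C@H](OCc4ccc(OC)cc4)[C@@]5(C(C)C(=O)O)O[C@@H]5C1 | intermediate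
24 | (7S,8S)-8-hydroxy-19,7-lactone (C17 epimers) | C=C1/C=C\[C@H](O[Si](CC)(CC)CC)[C@@]2(C)[C@H]3O[C@H]3[C@@H](O[Si](CC)(CC)CC)[C@@](C)(O[Si](CC)(CC)CC)[C@@H]2[C@H](OCc4ccc(OC)cc4)[C@]5(O)C(C)C(=O)O[C@H]5C1 | intermediate
25 | (17R)-lactone (Me-18 cis to 8-OH) | C=C1/C=C\[C@H](O[Si](CC)(CC)CC)[C@@]2(C)[C@H]3O[C@H]3[C@@H](O[Si](CC)(CC)CC)[C@@](C)(O[Si](CC)(CC)CC)[C@@H]2[C@H](OCc4ccc(OC)cc4)[C@]5(O)[C@@H](C)C(=O)O[C@H]5C1 | intermediate
26 | 9-ol of 25 | C=C1/C=C\[C@H](O[Si](CC)(CC)CC)[C@@]2(C)[C@H]3O[C@H]3[C@@H](O[Si](CC)(CC)CC)[C@@](C)(O[Si](CC)(CC)CC)[C@@H]2[C@H](O)[C@]5(O)[C@@H](C)C(=O)O[C@H]5C1 | intermediate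
27 | 9-acetate | C=C1/C=C\[C@H](O[Si](CC)(CC)CC)[C@@]2(C)[C@H]3O[C@H]3[C@@H](O[Si](CC)(CC)CC)[C@@](C)(O[Si](CC)(CC)CC)[C@@H]2[C@H](OC(C)=O)[C@]5(O)[C@@H](C)C(=O)O[C@H]5C1 | intermediate
28 | 9-acetoxy-2,8,11,12-tetrol (2-, 11- and 12-OH freed) | C=C1/C=C\[C@H](O)[C@@]2(C)[C@H]3O[C@H]3[C@@H](O)[C@@](C)(O)[C@@H]2[C@H](OC(C)=O)[C@]5(O)[C@@H](C)C(=O)O[C@H]5C1 | intermediate
29 | 2,12-dibutanoate (6-deschloro target) | C=C1/C=C\[C@H](OC(=O)CCC)[C@@]2(C)[C@H]3O[C@H]3[C@@H](OC(=O)CCC)[C@@](C)(O)[C@@H]2[C@H](OC(C)=O)[C@]5(O)[C@@H](C)C(=O)O[C@H]5C1 | intermediate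
30 | (6R)-6-hydroxy derivative of 29 | C=C1/C=C\[C@H](OC(=O)CCC)[C@@]2(C)[C@H]3O[C@H]3[C@@H](OC(=O)CCC)[C@@](C)(O)[C@@H]2[C@H](OC(C)=O)[C@]5(O)[C@@H](C)C(=O)O[C@H]5[C@@H]1O | intermediate
31 | CNP0188106.1: (1S,2S,3Z,6S,7R,8R,9S,10S,11S,12R,13R,14R,17R)-9-acetoxy-2,12-bis(butanoyloxy)-6-chloro-13,14-epoxy-8,11-dihydroxybriara-3,5(16)-dien-19,7-olide | C=C1/C=C\[C@H](OC(=O)CCC)[C@@]2(C)[C@H]3O[C@H]3[C@@H](OC(=O)CCC)[C@@](C)(O)[C@@H]2[C@H](OC(C)=O)[C@]2(O)[C@@H](C)C(=O)O[C@H]2[C@H]1Cl | target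

**Totals**
Total step count: 26. Longest linear sequence: 26 steps (1 → 31); quinone 3 enters at step 2.

**Three steps most likely to fail**

Step 16 (allenyl anionic oxy-Cope and enolate triflation). The alkoxide may isomerise the allene, cyclise onto it, or the enolate may scramble before trapping. The fallback sets out from 17 and avoids any anion during the rearrangement. Silylation (Me3SiOTf, 2,6-lutidine) gives the trimethylsilyl ether F1. A thermal siloxy-Cope rearrangement (o-xylene, 150 °C), still driven by loss of the allene, gives the (Z)-trimethylsilyl enol ether F2. MeLi (THF, −78 °C) then PhNTf2 turns F2 into enol triflate 20, where the main route resumes.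

Step 19 (chemo- and face-selective epoxidation–lactonisation). The peracid may attack the C3=C4–C5=C16 diene instead. The fallback sets out from ester 21 and replaces electronic selectivity by hydroxyl delivery. iBu2AlH reduces the ester to the homoallylic primary alcohol F3. VO(acac)2/tBuOOH then epoxidises only the C7=C8 bond to give the epoxy alcohol F4. Oxidation of the primary alcohol (TEMPO, PhI(OAc)2; then NaClO2) gives epoxy acid 23, which lactonises to 24.

Step 25 (allylic hydroxylation at C6). The stereochemical prediction rests on a conformational model, and the 6-epimer or a mixture may form. The fallback sets out from 30 as whatever epimer mixture is obtained and makes the centre reagent-controlled. Dess–Martin periodinane oxidises it to the cross-conjugated enone F5. Reduction with (R)-2-methyl-CBS-oxazaborolidine and catecholborane (PhMe, −78 °C; the alkenyl branch acts as the larger group) returns (6R)-30, which goes on to step 26.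

**Further compounds**
F1 | step 16 | 8β-trimethylsilyl ether of 17 | C=C=C[C@H]1[C@H](O[Si](CC)(CC)CC)[C@@]2(C)[C@H]3O[C@H]3[C@@H](O[Si](CC)(CC)CC)[C@@](C)(O[Si](CC)(CC)CC)[C@@H]2[C@H](OCc4ccc(OC)cc4)[C@@]1(O[Si](C)(C)C)C=C
F2 | step 16 | (3Z,7Z)-8-trimethylsilyloxy triene (silyl enol ether of the ring-expanded ketone) | C=C1/C=C\[C@H](O[Si](CC)(CC)CC)[C@@]2(C)[C@H]3O[C@H]3[C@@H](O[Si](CC)(CC)CC)[C@@](C)(O[Si](CC)(CC)CC)[C@@H]2[C@H](OCc4ccc(OC)cc4)/C(O[Si](C)(C)C)=C/C1
F3 | step 19 | homoallylic primary alcohol from 21 (C19 as CH2OH; C17 epimers) | C=C1/C=C\[C@H](O[Si](CC)(CC)CC)[C@@]2(C)[C@H]3O[C@H]3[C@@H](O[Si](CC)(CC)CC)[C@@](C)(O[Si](CC)(CC)CC)[C@@H]2[C@H](OCc4ccc(OC)cc4)/C(C(C)CO)=C/C1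
F4 | step 19 | trans-7,8-epoxy primary alcohol (C17 epimers) | C=C1/C=C\[C@H](O[Si](CC)(CC)CC)[C@@]2(C)[C@H]3O[C@H]3[C@@H](O[Si](CC)(CC)CC)[C@@](C)(O[Si](CC)(CC)CC)[C@@H]2[C@H](OCc4ccc(OC)cc4)[C@@]5(C(C)CO)O[C@@H]5C1
F5 | step 25 | 6-oxo compound (C5 methylene enone) | C=C1/C=C\[C@H](OC(=O)CCC)[C@@]2(C)[C@H]3O[C@H]3[C@@H](OC(=O)CCC)[C@@](C)(O)[C@@H]2[C@H](OC(C)=O)[C@]5(O)[C@@H](C)C(=O)O[C@H]5C1=O
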